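## Retrosynthetic overview

1. Target ⇒ 6α‑tigloyloxy‑7‑en‑17‑al (Pinnick oxidation) ⇒ 6α‑hydroxy‑7‑en‑17‑al already carrying the butenolide (acylation).
2. C11–C12 bond (decalin to butenolide): visible‑light decarboxylative radical addition–elimination of the C12 carboxylic acid onto racemic O‑acetyl tulipalin B, which is made by a Baylis–Hillman/lactonisation sequence.
3. C6–O bond: peracid oxidation of the silyl dienol ether of the Δ7‑17‑enal on the α face (substrate control); the enal comes from SeO2 oxidation of the C17 methyl of the Δ7 ester obtained by acid methanolysis of (+)‑sclareolide.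
4. Ring order: rings A and B with C5, C9 and C10 are bought in sclareolide (its lactone ring is opened first and its carbonyl carbon later leaves as CO2); the butenolide ring is built separately and attached late.

Assumption: the SMILES is read as the normal‑labdane enantiomer (5S,6S,9R,10R; 5α‑H, 9α‑H, 10β‑CH3, 6α‑acyloxy) carrying an (E)‑2‑methylbut‑2‑enoate (tiglate); labdane numbering is used throughout.

## Route

Step 1
Reactants: 1 (+)-sclareolide
Product: 2 methyl 13,14,15,16-tetranorlabd-7-en-12-oate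
Conditions: H2SO4 (conc.), MeOH, 50 °C; AgNO3–SiO2 chromatography
Reagents that add atoms: methanol, CO
Why: Acid‑catalysed alkyl–oxygen cleavage of the tertiary lactone (E1) gives the C8 cation, which loses the axial C7 proton to the trisubstituted Δ7 alkene while Fischer esterification stops relactonisation; the Δ8(17) and Δ8 isomers formed alongside are removed on AgNO3–SiO2, and C5, C9 and C10 are untouched.

Step 2
Reactants: 2 methyl 13,14,15,16-tetranorlabd-7-en-12-oate
Product: 4 methyl 17-oxo-13,14,15,16-tetranorlabd-7-en-12-oate, via methyl 17-hydroxy-13,14,15,16-tetranorlabd-7-en-12-oate 3 (not isolated)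
Conditions: SeO2 (2 equiv), 1,4-dioxane/H2O (30:1), 100 °C
Reagents that add atoms: selenium dioxide, O=[Se]=O
Why: Riley oxidation (ene reaction then [2,3]-shift) attacks the allylic position on the more substituted alkene carbon, where the C17 methyl reacts in preference to the tertiary, hindered C9–H, and the primary allylic alcohol 3 is oxidised on to the enal under the same conditions; no stereocentre is formed.

Step 3
Reactants: 4 methyl 17-oxo-13,14,15,16-tetranorlabd-7-en-12-oate
Product: 6 17-oxo-13,14,15,16-tetranorlabd-7-en-12-oic acid, via lithium carboxylate 5 (not isolated)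
Conditions: LiOH, THF/H2O (3:1), 23 °C; then 1 M HCl
Reagents that add atoms: lithium hydroxide, [Li+].[OH-]
Why: Saponification of the unhindered methyl ester; the enal has no α‑hydrogen and C9–H is only cross‑conjugated, so C9 keeps its configuration.

Step 4
Reactants: 6 17-oxo-13,14,15,16-tetranorlabd-7-en-12-oic acid
Product: 9 6α-hydroxy-17-oxo-13,14,15,16-tetranorlabd-7-en-12-oic acid, via bis(triethylsilyl) dienol ether 7 (not isolated), via triethylsilyl ester of the 6α-hydroxy enal 8 (not isolated)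
Conditions: Et3SiOTf (2.5 equiv), Et3N, CH2Cl2, −78 → 0 °C; pentane, filter, concentrate; then 3-chloroperbenzoic acid (mCPBA, 1.05 equiv), hexane/CH2Cl2, −20 °C; then 1 M HCl, THF, 23 °C
Reagents that add atoms: 3-chloroperbenzoic acid, OOC(=O)c1cccc(Cl)c1; triethylsilyl triflate, CC[Si](CC)(CC)OS(=O)(=O)C(F)(F)F (its silicon stays only in 7 and 8)
Why: Soft γ‑enolisation gives the silyl dienol ether and a vinylogous Rubottom oxidation follows, the peracid epoxidising the distal C6=C7 bond on the α face because the β face is screened by the axial methyls on C4 and C10 (both 1,3‑syn to C6), so that epoxide opening under the silyloxy push places the new oxygen 6α and restores the 7‑en‑17‑al, after which aqueous acid cleaves the silyl ester.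

Step 5
Reactants: 10 methyl acrylate; 11 glycolaldehyde dimer (1,4-dioxane-2,5-diol)
Product: 14 rac-tulipalin B (4-hydroxy-3-methylideneoxolan-2-one), via glycolaldehyde 12 (not isolated), via methyl 3,4-dihydroxy-2-methylidenebutanoate 13 (not isolated)
Conditions: 1,4-diazabicyclo[2.2.2]octane (DABCO, 0.5 equiv), 1,4-dioxane/H2O (1:1), 23 °C; concentrate; then Amberlyst 15, MeCN, 40 °C
Reagents that add atoms: none
Why: Morita–Baylis–Hillman reaction of the acrylate with monomeric glycolaldehyde followed by acid‑catalysed γ‑lactonisation through the primary hydroxyl; the carbinol centre is racemic, which is harmless because it is destroyed in step 7.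

Step 6
Reactants: 14 rac-tulipalin B
Product: 15 rac-O-acetyltulipalin B ((4-methylidene-5-oxooxolan-3-yl) acetate)
Conditions: Ac2O, pyridine, CH2Cl2, 0 °C
Reagents that add atoms: acetic anhydride, CC(=O)OC(C)=O
Why: Standard O‑acetylation; the lactone has no α‑hydrogen, so the β‑acetate cannot eliminate before it is wanted.

Step 7
Reactants: 9 6α-hydroxy-17-oxo-13,14,15,16-tetranorlabd-7-en-12-oic acid; 15 rac-O-acetyltulipalin B
Product: 17 6α-hydroxy-17-oxolabda-7,13-dien-16,15-olide, via potassium carboxylate 16 (not isolated)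
Conditions: 2,4,5,6-tetra(carbazol-9-yl)isophthalonitrile (4CzIPN, 2 mol%), K2HPO4 (1.1 equiv), 15 (1.5 equiv, slow addition), DMSO, 456 nm LEDs, 25 °C, N2
Reagents that add atoms: dipotassium hydrogenphosphate, [K+].[K+].OP(=O)([O-])[O-] (its potassium stays only in 16)
Why: Proposed new method: a decarboxylative butenolide transfer in which photoexcited 4CzIPN oxidises carboxylate 16, loss of CO2 gives the primary C11 radical, this adds to the exocyclic methylene of 15 (which becomes C12), the tertiary α‑lactonyl radical is reduced by the photocatalyst radical anion to the lactone enolate, and the enolate expels the β‑acetate (E1cB) so that the new double bond can only lie in the ring (C13=C14), forming the C11–C12 bond and the α‑alkyl butenolide in one operation with no new stereocentre (the centre of racemic 15 is destroyed); the closest known reactions are photoredox decarboxylative Giese additions and decarboxylative radical allylations with acyclic Morita–Baylis–Hillman acetates or allyl sulfones, which have not been applied to a cyclic β‑acyloxy‑α‑methylene lactone to deliver a butenolide.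

Step 8
Reactants: 17 6α-hydroxy-17-oxolabda-7,13-dien-16,15-olide; 18 tigloyl chloride ((E)-2-methylbut-2-enoyl chloride)
Product: 19 6α-tigloyloxy-17-oxolabda-7,13-dien-16,15-olide
Conditions: pyridine, 4-(dimethylamino)pyridine (cat.), CH2Cl2, 0 → 23 °C
Reagents that add atoms: none
Why: Pyridine/DMAP acylation (nucleophilic catalysis) of the equatorial 6α‑alcohol with retention at C6; the weak base and low temperature avoid vinylketene formation so the E geometry of the tiglate is kept, and the butenolide and enal are inert.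

Step 9
Reactants: 19 6α-tigloyloxy-17-oxolabda-7,13-dien-16,15-olide
Product: 20 6α-tigloyloxylabda-7,13-dien-16,15-olid-17-oic acid (CNP0245290.2)
Conditions: NaClO2, NaH2PO4, 2-methyl-2-butene, t-BuOH/H2O, 0 → 23 °C
Reagents that add atoms: sodium chlorite, [Na+].[O-]Cl=O
Why: Pinnick (Lindgren) oxidation converts the α‑branched enal into the acid chemoselectively, 2‑methyl‑2‑butene removing HOCl so that the tiglate, the butenolide, the C7=C8 alkene and the allylic ester at C6 are untouched.

## Compound list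

1 | (+)-sclareolide ((3aR,5aS,9aS,9bR)-3a,6,6,9a-tetramethyldecahydronaphtho[2,1-b]furan-2(1H)-one) | CC1(CCC[C@]2([C@H]1CC[C@@]3([C@@H]2CC(=O)O3)C)C)C | starting material
2 | methyl 13,14,15,16-tetranorlabd-7-en-12-oate (5α-H, 9α-H, 10β-CH3) | C1C=C(C)[C@H](CC(=O)OC)[C@@]2(C)CCCC(C)(C)[C@H]12 | intermediate
3 | methyl 17-hydroxy-13,14,15,16-tetranorlabd-7-en-12-oate (formed in situ) | C1C=C(CO)[C@H](CC(=O)OC)[C@@]2(C)CCCC(C)(C)[C@H]12 | intermediate
4 | methyl 17-oxo-13,14,15,16-tetranorlabd-7-en-12-oate | C1C=C(C=O)[C@H](CC(=O)OC)[C@@]2(C)CCCC(C)(C)[C@H]12 | intermediate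
5 | lithium 17-oxo-13,14,15,16-tetranorlabd-7-en-12-oate (formed in situ) | C1C=C(C=O)[C@H](CC(=O)[O-])[C@@]2(C)CCCC(C)(C)[C@H]12.[Li+] | intermediate
6 | 17-oxo-13,14,15,16-tetranorlabd-7-en-12-oic acid | C1C=C(C=O)[C@H](CC(=O)O)[C@@]2(C)CCCC(C)(C)[C@H]12 | intermediate
7 | triethylsilyl 17-(triethylsilyloxy)-13,14,15,16-tetranorlabda-6,8(17)-dien-12-oate (C8=C17 geometry not defined; formed in situ) | C1=CC(=CO[Si](CC)(CC)CC)[C@H](CC(=O)O[Si](CC)(CC)CC)[C@@]2(C)CCCC(C)(C)[C@H]12 | intermediate
8 | triethylsilyl 6α-hydroxy-17-oxo-13,14,15,16-tetranorlabd-7-en-12-oate (formed in situ) | O[C@H]1C=C(C=O)[C@H](CC(=O)O[Si](CC)(CC)CC)[C@@]2(C)CCCC(C)(C)[C@H]12 | intermediate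
9 | 6α-hydroxy-17-oxo-13,14,15,16-tetranorlabd-7-en-12-oic acid | O[C@H]1C=C(C=O)[C@H](CC(=O)O)[C@@]2(C)CCCC(C)(C)[C@H]12 | intermediate
10 | methyl acrylate | C=CC(=O)OC | starting material
11 | glycolaldehyde dimer (1,4-dioxane-2,5-diol) | OC1COC(O)CO1 | starting material
12 | glycolaldehyde (formed in situ) | OCC=O | intermediate
13 | methyl 3,4-dihydroxy-2-methylidenebutanoate (racemic; formed in situ) | C=C(C(=O)OC)C(O)CO | intermediate
14 | rac-tulipalin B (4-hydroxy-3-methylideneoxolan-2-one) | C=C1C(O)COC1=O | intermediate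
15 | rac-O-acetyltulipalin B ((4-methylidene-5-oxooxolan-3-yl) acetate) | C=C1C(OC(C)=O)COC1=O | intermediate
16 | potassium 6α-hydroxy-17-oxo-13,14,15,16-tetranorlabd-7-en-12-oate (formed in situ) | O[C@H]1C=C(C=O)[C@H](CC(=O)[O-])[C@@]2(C)CCCC(C)(C)[C@H]12.[K+] | intermediate
17 | 6α-hydroxy-17-oxolabda-7,13-dien-16,15-olide | O[C@H]1C=C(C=O)[C@H](CCC2=CCOC2=O)[C@@]2(C)CCCC(C)(C)[C@H]12 | intermediate
18 | tigloyl chloride ((E)-2-methylbut-2-enoyl chloride) | C/C=C(\C)C(Cl)=O | starting material
19 | 6α-tigloyloxy-17-oxolabda-7,13-dien-16,15-olide | C/C=C(\C)C(=O)O[C@H]1C=C(C=O)[C@H](CCC2=CCOC2=O)[C@@]2(C)CCCC(C)(C)[C@H]12 | intermediate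
20 | 6α-tigloyloxylabda-7,13-dien-16,15-olid-17-oic acid (5S,6S,9R,10R; CNP0245290.2) | C/C=C(\C)C(=O)O[C@H]1C=C(C(=O)O)[C@H](CCC2=CCOC2=O)[C@@]2(C)CCCC(C)(C)[C@H]12 | target

## Step count and risks

Total step count: 9. Longest linear sequence: 7 (steps 1, 2, 3, 4, 7, 8, 9 from 1); steps 5 and 6 make the coupling partner.

**Step 7 (the proposed new coupling).** The unactivated primary carboxylate may be oxidised sluggishly, and carboxylate 16 can also attack 15 as a nucleophile (SN2′ O‑allylation) before the radical path takes over. The fallback uses known chemistry and sets out from 9. Steglich‑type esterification with 1‑hydroxypyridine‑2(1H)‑thione (DCC, CH2Cl2, 0 °C, dark) gives the Barton ester 2‑thioxopyridin‑1(2H)‑yl 6α‑hydroxy‑17‑oxo‑13,14,15,16‑tetranorlabd‑7‑en‑12‑oate F10. Visible‑light photolysis of this ester with an excess of commercial α‑methylene‑γ‑butyrolactone (C=C1CCOC1=O) gives, by decarboxylation, radical addition and thiopyridyl group transfer, 6α‑hydroxy‑17‑oxo‑13‑(pyridin‑2‑ylsulfanyl)labd‑7‑en‑16,15‑olide F11. Oxidation with mCPBA at −78 °C gives the sulfoxide 6α‑hydroxy‑17‑oxo‑13‑(pyridin‑2‑ylsulfinyl)labd‑7‑en‑16,15‑olide F12, which on warming in toluene undergoes syn‑elimination into the ring and comes back to the route at 17.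

**Step 4 (site and face of the oxidation).** The peracid could attack C6 from the β face, or the enol ether bond instead of C6=C7. If the β‑face product forms, step 4 run from 6 gives, through 7, triethylsilyl 6β‑hydroxy‑17‑oxo‑13,14,15,16‑tetranorlabd‑7‑en‑12‑oate F6 and, after the acid work‑up, 6β‑hydroxy‑17‑oxo‑13,14,15,16‑tetranorlabd‑7‑en‑12‑oic acid F7. This acid is carried through the step 7 coupling (or its fallback), by way of potassium 6β‑hydroxy‑17‑oxo‑13,14,15,16‑tetranorlabd‑7‑en‑12‑oate F8, to 6β‑hydroxy‑17‑oxolabda‑7,13‑dien‑16,15‑olide F9. The tiglate is then installed with inversion by a Mitsunobu reaction (tiglic acid, PPh3, diisopropyl azodicarboxylate, toluene, 0 → 23 °C), the α face being open to the carboxylate, which comes back to the route at 19.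

**Step 1 (alkene position).** The E1 opening may give too much of the Δ8(17) and Δ8 isomers. The fallback sets out from 1 and fixes the alkene position by an epoxide isomerisation instead. Saponification (KOH, MeOH/H2O) gives potassium 8α‑hydroxy‑13,14,15,16‑tetranorlabdan‑12‑oate F1, and MeI in DMF gives methyl 8α‑hydroxy‑13,14,15,16‑tetranorlabdan‑12‑oate F2. SOCl2/pyridine at −78 °C passes through the chlorosulfite methyl 8α‑(chlorosulfinyloxy)‑13,14,15,16‑tetranorlabdan‑12‑oate F3 to the exocyclic alkene methyl 13,14,15,16‑tetranorlabd‑8(17)‑en‑12‑oate F4. α‑Face epoxidation (mCPBA, NaHCO3, CH2Cl2) gives methyl 8α,17‑epoxy‑13,14,15,16‑tetranorlabdan‑12‑oate F5, and diethylaluminium 2,2,6,6‑tetramethylpiperidide (Et2AlTMP, toluene, 0 °C) removes a C7 proton to open it to the allylic alcohol. This comes back to the route at 3, here isolated, and MnO2 in CH2Cl2 takes 3 on to 4.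

## Further compounds

F1 | step 1 | potassium 8α-hydroxy-13,14,15,16-tetranorlabdan-12-oate | C1C[C@@](C)(O)[C@H](CC(=O)[O-])[C@@]2(C)CCCC(C)(C)[C@H]12.[K+]
F2 | step 1 | methyl 8α-hydroxy-13,14,15,16-tetranorlabdan-12-oate | C1C[C@@](C)(O)[C@H](CC(=O)OC)[C@@]2(C)CCCC(C)(C)[C@H]12
F3 | step 1 | methyl 8α-(chlorosulfinyloxy)-13,14,15,16-tetranorlabdan-12-oate | C1C[C@@](C)(OS(=O)Cl)[C@H](CC(=O)OC)[C@@]2(C)CCCC(C)(C)[C@H]12
F4 | step 1 | methyl 13,14,15,16-tetranorlabd-8(17)-en-12-oate | C1CC(=C)[C@H](CC(=O)OC)[C@@]2(C)CCCC(C)(C)[C@H]12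
F5 | step 1 | methyl 8α,17-epoxy-13,14,15,16-tetranorlabdan-12-oate | C1C[C@]4(CO4)[C@H](CC(=O)OC)[C@@]2(C)CCCC(C)(C)[C@H]12
F6 | step 4 | triethylsilyl 6β-hydroxy-17-oxo-13,14,15,16-tetranorlabd-7-en-12-oate | O[C@@H]1C=C(C=O)[C@H](CC(=O)O[Si](CC)(CC)CC)[C@@]2(C)CCCC(C)(C)[C@H]12
F7 | step 4 | 6β-hydroxy-17-oxo-13,14,15,16-tetranorlabd-7-en-12-oic acid | O[C@@H]1C=C(C=O)[C@H](CC(=O)O)[C@@]2(C)CCCC(C)(C)[C@H]12
F8 | step 4 | potassium 6β-hydroxy-17-oxo-13,14,15,16-tetranorlabd-7-en-12-oate | O[C@@H]1C=C(C=O)[C@H](CC(=O)[O-])[C@@]2(C)CCCC(C)(C)[C@H]12.[K+]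
F9 | step 4 | 6β-hydroxy-17-oxolabda-7,13-dien-16,15-olide | O[C@@H]1C=C(C=O)[C@H](CCC2=CCOC2=O)[C@@]2(C)CCCC(C)(C)[C@H]12
F10 | step 7 | 2-thioxopyridin-1(2H)-yl 6α-hydroxy-17-oxo-13,14,15,16-tetranorlabd-7-en-12-oate | O[C@H]1C=C(C=O)[C@H](CC(=O)ON3C=CC=CC3=S)[C@@]2(C)CCCC(C)(C)[C@H]12
F11 | step 7 | 6α-hydroxy-17-oxo-13-(pyridin-2-ylsulfanyl)labd-7-en-16,15-olide (C13 epimers) | O[C@H]1C=C(C=O)[C@H](CCC3(Sc4ccccn4)CCOC3=O)[C@@]2(C)CCCC(C)(C)[C@H]12
F12 | step 7 | 6α-hydroxy-17-oxo-13-(pyridin-2-ylsulfinyl)labd-7-en-16,15-olide (C13 and sulfur epimers) | O[C@H]1C=C(C=O)[C@H](CCC3(S(=O)c4ccccn4)CCOC3=O)[C@@]2(C)CCCC(C)(C)[C@H]12
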